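**Plan**

- Retrosynthesis: the two angelate C–O bonds are cut first and the C6 carbinol is taken back to a ketone. C1–C10 and C4–C5 are then cut together, which opens both rings to an acyclic allylsilane ene-dione. That chain is cut at C5–C6 (alkenyl–carbonyl) and at C2–C3 (aldol).
- Feature used: the five-membered ring is numbered C1 (quaternary, methyl), C2 (ester), C3, C4 (hydroxyl, isopropyl), C5 (H), and the seven-membered ring continues C6 (ester), C7, C8 (methyl), C9, C10. The C6 oxygen makes C5=C1 an enone with C1 as acceptor, C8=C9 with C10 is a transposed allylsilane, and the C4 oxygen sits β to C6, an aldol relationship between C5 and C4.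
- Forward: a C6–C10 allylsilane aldehyde (Claisen) and a C1–C5 vinyl iodide ketone (asymmetric aldol) are joined at C5–C6 and oxidised. One Lewis acid operation then closes the seven-membered ring (C1–C10) and, from the enolate so formed, the five-membered ring (C4–C5). Ketone reduction, desilylation and double angeloylation finish the route.
- Stereochemistry: C2 comes from a catalyst-controlled Mukaiyama aldol, C1 from 1,2-induction by C2, C4 and C5 from the chelated, reversible aldol, C6 from hydride delivery by the C4 hydroxyl, and both ester alkenes from angelic acid itself.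

Key step: step 10

Locants C1–C10 in the text are those of the plan; β is the face of the C1 methyl group.

Assumption: C8 is carried as a racemate because it becomes trigonal in step 10, and the bisphosphoramide antipode in step 6 is the one that directs the enol ether to the aldehyde Si face, to be confirmed by Mosher ester analysis of 12.

**Route**

Step 1
Reactants: 1 but-2-yn-1-ol
Product: 2 (Z)-3-[benzyl(dimethyl)silyl]but-2-en-1-ol
Conditions: BnMe2SiH (1.2 equiv), [Cp*Ru(MeCN)3]PF6 (1 mol %), acetone, 0 °C → rt
Reagents that add atoms: benzyl(dimethyl)silane, C[SiH](C)Cc1ccccc1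
Why: Ruthenium-catalysed trans-hydrosilylation of a propargylic alcohol places silicon on the alkyne carbon distal to the hydroxyl and adds H and Si anti, which should give the Z vinylsilane; the alkene geometry has no consequence after step 2.

Step 2
Reactants: 2 (Z)-3-[benzyl(dimethyl)silyl]but-2-en-1-ol
Product: 4 3-[benzyl(dimethyl)silyl]-3-methylpent-4-enal (racemic), via allyl vinyl ether 3 (not isolated)
Conditions: butyl vinyl ether (excess), Pd(OCOCF3)2 (1 mol %), 4,7-diphenyl-1,10-phenanthroline (1 mol %), Et3N, 75 °C; evaporate; PhMe, 170 °C (sealed tube)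
Reagents that add atoms: butyl vinyl ether, C=COCCCC
Why: Palladium-catalysed transfer vinylation followed by the aliphatic Claisen rearrangement through a chair [3,3] transition state should create the quaternary allylsilane carbon C8 and the C6 aldehyde together; C8 forms as a racemate.

Step 3
Reactants: 5 prop-2-yn-1-ol
Product: 7 (E)-3-iodo-2-methylprop-2-en-1-ol, via alkenylalane 6 (not isolated)
Conditions: Me3Al (3 equiv), Cp2ZrCl2 (0.25 equiv), CH2Cl2, 0 °C → rt; then I2, THF, −30 → 0 °C; aq. K2CO3
Reagents that add atoms: trimethylaluminium, C[Al](C)C; iodine, II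
Why: Zirconium-catalysed carboalumination (Negishi) adds methyl and aluminium syn across the alkyne with methyl at the internal carbon, and iodinolysis of the C–Al bond with retention should give the E iodide.

Step 4
Reactants: 7 (E)-3-iodo-2-methylprop-2-en-1-ol
Product: 8 (E)-3-iodo-2-methylprop-2-enal
Conditions: MnO2 (15 equiv), CH2Cl2, rt
Reagents that add atoms: none
Why: Allylic alcohol oxidation with MnO2 stops at the enal and leaves the vinyl iodide and its geometry untouched.

Step 5
Reactants: 9 3-methylbutan-2-one
Product: 11 trimethyl[(3-methylbut-1-en-2-yl)oxy]silane, via lithium enolate 10 (not isolated)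
Conditions: LiN(i-Pr)2 (1.05 equiv), THF, −78 °C; Me3SiCl, −78 °C → rt
Reagents that add atoms: chlorotrimethylsilane, C[Si](C)(C)Cl
Why: Kinetic deprotonation takes a proton from the methyl group rather than the isopropyl methine, and O-silylation traps the less substituted enolate as the silyl enol ether.

Step 6
Reactants: 8 (E)-3-iodo-2-methylprop-2-enal; 11 trimethyl[(3-methylbut-1-en-2-yl)oxy]silane
Product: 12 (5S,6E)-5-hydroxy-7-iodo-2,6-dimethylhept-6-en-3-one
Conditions: SiCl4 (1.5 equiv), BINAM-derived bisphosphoramide (5 mol %, antipode for Si-face attack), i-Pr2NEt (10 mol %), CH2Cl2, −78 °C; aq. NaHCO3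
Reagents that add atoms: none
Why: Lewis base-catalysed, SiCl4-mediated Mukaiyama aldol addition: the phosphoramide-bound trichlorosilyl cation activates the enal and the enol ether adds through an open transition state to the aldehyde Si face, which forms C2–C3 and should set C2 as S.

Step 7
Reactants: 12 (5S,6E)-5-hydroxy-7-iodo-2,6-dimethylhept-6-en-3-one
Product: 13 (5S,6E)-5-{[tert-butyl(dimethyl)silyl]oxy}-7-iodo-2,6-dimethylhept-6-en-3-one
Conditions: t-BuMe2SiCl, imidazole, DMF, rt
Reagents that add atoms: tert-butyl(chloro)dimethylsilane, CC(C)(C)[Si](C)(C)Cl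
Why: Standard silylation of a secondary alcohol under near-neutral conditions, which avoid β-elimination of the aldol and enol silylation of the ketone.

Step 8
Reactants: 13 (5S,6E)-5-{[tert-butyl(dimethyl)silyl]oxy}-7-iodo-2,6-dimethylhept-6-en-3-one; 4 3-[benzyl(dimethyl)silyl]-3-methylpent-4-enal
Product: 14 (5S,6E)-10-[benzyl(dimethyl)silyl]-5-{[tert-butyl(dimethyl)silyl]oxy}-8-hydroxy-2,6,10-trimethyldodeca-6,11-dien-3-one (epimers at the carbinol and silane carbons)
Conditions: CrCl2 (4 equiv), NiCl2 (2 mol %), DMSO, rt
Reagents that add atoms: none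
Why: Nozaki–Hiyama–Kishi coupling: the alkenylchromium species formed from the vinyl iodide with retention of geometry adds to the aldehyde and not to the ketone, forming C5–C6; the new carbinol centre forms without control and is removed in step 9.

Step 9
Reactants: 14 the coupled allylic alcohol
Product: 15 (5S,6E)-10-[benzyl(dimethyl)silyl]-5-{[tert-butyl(dimethyl)silyl]oxy}-2,6,10-trimethyldodeca-6,11-diene-3,8-dione (both epimers at the silane carbon)
Conditions: Dess–Martin periodinane (1.5 equiv), NaHCO3, CH2Cl2, 0 °C → rt
Reagents that add atoms: none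
Why: Dess–Martin oxidation of the allylic alcohol should give the E enone under buffered conditions that spare the allylsilane and the silyl ether.

Step 10
Reactants: 15 the acyclic allylsilane ene-dione
Product: 17 (1S,3R,3aR,8aR)-1-{[tert-butyl(dimethyl)silyl]oxy}-3-hydroxy-6,8a-dimethyl-3-(propan-2-yl)-2,3,3a,5,8,8a-hexahydro-1H-azulen-4-one, via aluminium enolate 16 (not isolated)
Conditions: EtAlCl2 (3 equiv), CH2Cl2, −78 → 0 °C; aq. NaHCO3
Reagents that add atoms: none
Why: Proposed new method: EtAlCl2 on the C6 carbonyl makes C1 a tertiary oxyallyl cation, the allylsilane terminus C10 adds to it (anti SE2', 7-endo-trig at the enone), loss of BnMe2SiCl from the β-silyl cation leaves the alkene only at C8=C9, and the aluminium enolate 16 then closes through C5 onto the Lewis acid-bound C4 ketone (5-(enolexo)-exo-trig aldol). The closest known reaction types are the intramolecular Hosomi–Sakurai annulation to seven-membered rings and the tandem conjugate addition–intramolecular aldol reaction, which have not been merged on an acyclic chain in this endo sense. C1 is controlled by C2 through 1,2-induction: with C2–H next to the C1 methyl group (A(1,2) strain) the C3 branch that carries the second complexed carbonyl shields one face, and C10 enters anti to it, which places C10 cis to the C2 silyloxy group on the future five-membered ring. C4 and C5 are controlled by the aluminium bridge between O4 and O6 (hydroxyl cis to C6, isopropyl anti) and by reversibility of the aldol on warming to 0 °C, which is counted on to drain a kinetic cis-fused aldolate into the trans-fused chelate. The step needs attack of C10 at C1 and not at the C6 carbonyl, secured by the 5-endo geometry of that alternative, and survival of the silyl ether and of the acid-labile tertiary allylsilane, for which a proton-scavenging alkylaluminium chloride is preferred to TiCl4. Both C8 epimers of 15 converge because C8 becomes trigonal.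

Step 11
Reactants: 17 the trans-fused ketol
Product: 18 (1S,3R,3aS,4S,8aR)-1-{[tert-butyl(dimethyl)silyl]oxy}-6,8a-dimethyl-3-(propan-2-yl)-1,2,3,3a,4,5,8,8a-octahydroazulene-3,4-diol
Conditions: Me4NBH(OAc)3 (5 equiv), MeCN–AcOH (1:1), −30 → −20 °C
Reagents that add atoms: none
Why: Hydroxyl-directed (Evans–Saksena) reduction: the C4 hydroxyl exchanges onto boron and delivers hydride within a six-membered transition state to the β-face of the C6 carbonyl, which should give the C6 α-alcohol trans to the C4 hydroxyl.

Step 12
Reactants: 18 the silylated diol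
Product: 19 (1S,3R,3aS,4S,8aR)-6,8a-dimethyl-3-(propan-2-yl)-1,2,3,3a,4,5,8,8a-octahydroazulene-1,3,4-triol
Conditions: Bu4NF (3 equiv), THF, rt → 40 °C
Reagents that add atoms: none
Why: Fluoride cleavage of the silyl ether; no stereocentre is touched and the diol and the alkene are inert to fluoride.

Step 13
Reactants: 19 the triol; 20 angelic acid [(Z)-2-methylbut-2-enoic acid]
Product: 22 (1S,3R,3aS,4S,8aR)-3-hydroxy-6,8a-dimethyl-3-(propan-2-yl)-1,2,3,3a,4,5,8,8a-octahydroazulene-1,4-diyl bis[(2Z)-2-methylbut-2-enoate] (CNP0303897.1), via angelic 2,4,6-trichlorobenzoic anhydride 21 (not isolated)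
Conditions: 20 (5 equiv), 2,4,6-Cl3C6H2COCl (5 equiv), Et3N, PhMe, rt; then 19, 80 °C
Reagents that add atoms: none
Why: Yamaguchi-type mixed anhydride acylation without a nucleophilic catalyst: the two secondary alcohols attack the unhindered angeloyl carbonyl, the tertiary C4 hydroxyl stays free, and the absence of DMAP should prevent isomerisation of the Z enoate to the tiglate.

**Compound list**

1 | but-2-yn-1-ol | CC#CCO | starting material
2 | (Z)-3-[benzyl(dimethyl)silyl]but-2-en-1-ol | C/C(=C/CO)[Si](C)(C)Cc1ccccc1 | intermediate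
3 | benzyl[(2Z)-4-(ethenyloxy)but-2-en-2-yl]dimethylsilane | C/C(=C/COC=C)[Si](C)(C)Cc1ccccc1 | intermediate
4 | 3-[benzyl(dimethyl)silyl]-3-methylpent-4-enal (racemic) | C=CC(C)(CC=O)[Si](C)(C)Cc1ccccc1 | intermediate
5 | prop-2-yn-1-ol | C#CCO | starting material
6 | [(1E)-3-(dimethylalumanyloxy)-2-methylprop-1-en-1-yl]dimethylalane | C/C(=C\[Al](C)C)CO[Al](C)C | intermediate
7 | (E)-3-iodo-2-methylprop-2-en-1-ol | C/C(=C\I)CO | intermediate
8 | (E)-3-iodo-2-methylprop-2-enal | C/C(=C\I)C=O | intermediate
9 | 3-methylbutan-2-one | CC(C)C(C)=O | starting material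
10 | lithium 3-methylbut-1-en-2-olate | [Li]OC(=C)C(C)C | intermediate
11 | trimethyl[(3-methylbut-1-en-2-yl)oxy]silane | C=C(O[Si](C)(C)C)C(C)C | intermediate
12 | (5S,6E)-5-hydroxy-7-iodo-2,6-dimethylhept-6-en-3-one | I/C=C(C)/[C@@H](O)CC(=O)C(C)C | intermediate
13 | (5S,6E)-5-{[tert-butyl(dimethyl)silyl]oxy}-7-iodo-2,6-dimethylhept-6-en-3-one | I/C=C(C)/[C@@H](O[Si](C)(C)C(C)(C)C)CC(=O)C(C)C | intermediate
14 | (5S,6E)-10-[benzyl(dimethyl)silyl]-5-{[tert-butyl(dimethyl)silyl]oxy}-8-hydroxy-2,6,10-trimethyldodeca-6,11-dien-3-one, epimers at the carbinol and silane carbons | C=CC(C)([Si](C)(C)Cc1ccccc1)CC(O)/C=C(C)/[C@@H](O[Si](C)(C)C(C)(C)C)CC(=O)C(C)C | intermediate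
15 | (5S,6E)-10-[benzyl(dimethyl)silyl]-5-{[tert-butyl(dimethyl)silyl]oxy}-2,6,10-trimethyldodeca-6,11-diene-3,8-dione, both epimers at the silane carbon | C=CC(C)([Si](C)(C)Cc1ccccc1)CC(=O)/C=C(C)/[C@@H](O[Si](C)(C)C(C)(C)C)CC(=O)C(C)C | intermediate
16 | chloro(ethyl)aluminium (3R)-3-[(1S)-1-{[tert-butyl(dimethyl)silyl]oxy}-4-methyl-3-oxopentyl]-3,6-dimethylcyclohepta-1,5-dien-1-olate | CC[Al](Cl)OC1=C[C@@](C)(CC=C(C)C1)[C@@H](O[Si](C)(C)C(C)(C)C)CC(=O)C(C)C | intermediate
17 | (1S,3R,3aR,8aR)-1-{[tert-butyl(dimethyl)silyl]oxy}-3-hydroxy-6,8a-dimethyl-3-(propan-2-yl)-2,3,3a,5,8,8a-hexahydro-1H-azulen-4-one | O=C1CC(C)=CC[C@@]2(C)[C@@H](O[Si](C)(C)C(C)(C)C)C[C@@](O)(C(C)C)[C@H]12 | intermediate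
18 | (1S,3R,3aS,4S,8aR)-1-{[tert-butyl(dimethyl)silyl]oxy}-6,8a-dimethyl-3-(propan-2-yl)-1,2,3,3a,4,5,8,8a-octahydroazulene-3,4-diol | O[C@H]1CC(C)=CC[C@@]2(C)[C@@H](O[Si](C)(C)C(C)(C)C)C[C@@](O)(C(C)C)[C@H]12 | intermediate
19 | (1S,3R,3aS,4S,8aR)-6,8a-dimethyl-3-(propan-2-yl)-1,2,3,3a,4,5,8,8a-octahydroazulene-1,3,4-triol | O[C@H]1CC(C)=CC[C@@]2(C)[C@@H](O)C[C@@](O)(C(C)C)[C@H]12 | intermediate
20 | angelic acid, (Z)-2-methylbut-2-enoic acid | C/C=C(/C)C(=O)O | starting material
21 | (2Z)-2-methylbut-2-enoic 2,4,6-trichlorobenzoic anhydride | C/C=C(/C)C(=O)OC(=O)c1c(Cl)cc(Cl)cc1Cl | intermediate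
22 | (1S,3R,3aS,4S,8aR)-3-hydroxy-6,8a-dimethyl-3-(propan-2-yl)-1,2,3,3a,4,5,8,8a-octahydroazulene-1,4-diyl bis[(2Z)-2-methylbut-2-enoate] | C/C=C(/C)C(=O)O[C@H]1CC(C)=CC[C@@]2(C)[C@@H](OC(=O)/C(C)=C\C)C[C@@](O)(C(C)C)[C@H]12 | target

**Step count**

Total: 13 steps. Longest linear sequence: 10 steps (5 → 7 → 8 → 12 → 13 → 14 → 15 → 17 → 18 → 19 → 22, steps 3, 4, 6–13).

**Steps most likely to fail**

1. Step 10 (new method). The 7-endo closure onto the fully substituted C1 may be slower than protodesilylation of the tertiary allylsilane. C10 may also enter on the C1 face anti to the silyloxy group (the polar Felkin–Anh alternative) and give the C1 epimer, or the cis-fused aldolate may fail to revert to the trans-fused one. The fallback uses known reactions only, sets out from 13 and returns at 17. CrCl2/NiCl2 coupling of 13 with 3-methylbut-3-enal would give the allylic alcohol F1, and Dess–Martin oxidation the skipped dienone F2. Intermolecular Hosomi–Sakurai conjugate allylation of F2 (allyltrimethylsilane, TiCl4, CH2Cl2, −78 °C), with the titanium enolate closing onto the C4 ketone, would give the cyclopentane ketol F3. Ring-closing metathesis of its allyl and 2-methylallyl groups with the second-generation Grubbs catalyst (CH2Cl2, 40 °C) would then form C8=C9 and the seven-membered ring of 17. Because C1–C10 is made intermolecularly here, the allyl donor, the Lewis acid and the O2 protecting group can be varied to fix the facial sense before the ring is closed.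

2. Step 13. Acylation of two hindered secondary alcohols may be slow enough for Z to E isomerisation of the activated angeloyl unit to compete, or may stop at a monoester. The fallback sets out from 19 and returns at 22. Esterification of both secondary alcohols with 2-[bis(2,2,2-trifluoroethoxy)phosphoryl]propanoic acid (DCC, DMAP, CH2Cl2) would give the bis(phosphonopropanoate) F4. A double Still–Gennari olefination with acetaldehyde (KN(SiMe3)2, 18-crown-6, THF, −78 °C) would then build both Z-2-methylbut-2-enoates on the molecule.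

3. Step 11. Ligand exchange of the hindered tertiary hydroxyl on boron may be slow, so that undirected hydride attacks the open α-face and facial selectivity at C6 is lost. The fallback sets out from 17 and returns at 18: SmI2 in THF–MeOH reduces the β-hydroxy ketone by electron transfer through a samarium chelate with the C4 hydroxyl, a process known to give anti-1,3-diols. No compound outside the route is formed.

**Further compounds**

F1 | step 10 | (5S,6E)-5-{[tert-butyl(dimethyl)silyl]oxy}-8-hydroxy-2,6,10-trimethylundeca-6,10-dien-3-one (carbinol epimers) | C=C(C)CC(O)/C=C(C)/[C@@H](O[Si](C)(C)C(C)(C)C)CC(=O)C(C)C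
F2 | step 10 | (5S,6E)-5-{[tert-butyl(dimethyl)silyl]oxy}-2,6,10-trimethylundeca-6,10-diene-3,8-dione | C=C(C)CC(=O)/C=C(C)/[C@@H](O[Si](C)(C)C(C)(C)C)CC(=O)C(C)C
F3 | step 10 | 1-[2-allyl-3-{[tert-butyl(dimethyl)silyl]oxy}-5-hydroxy-2-methyl-5-(propan-2-yl)cyclopentyl]-3-methylbut-3-en-1-one, configured at C1, C2, C4 and C5 as in 17 | C=C(C)CC(=O)[C@@H]1[C@@](C)(CC=C)[C@@H](O[Si](C)(C)C(C)(C)C)C[C@@]1(O)C(C)C
F4 | step 13 | triol 19 esterified at O2 and O6 with 2-[bis(2,2,2-trifluoroethoxy)phosphoryl]propanoic acid (epimers at the phosphonate carbons) | CC(C(=O)O[C@H]1CC(C)=CC[C@@]2(C)[C@@H](OC(=O)C(C)P(=O)(OCC(F)(F)F)OCC(F)(F)F)C[C@@](O)(C(C)C)[C@H]12)P(=O)(OCC(F)(F)F)OCC(F)(F)F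
F0 | step 11 | none | none
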